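Which of these flasks holds the most L at the end, when one charge is kept warm, kept cold, or held cold and then warmed?

| flask | E | J | G | temperature | remark | time |
|---|---|---|---|---|---|---|
| midnight | 1 M | 0.70 equiv | 0.30 M | −10 °C | run made earlier |  |
| summer | 2.2 M | 0.70 equiv | 0.30 M | 1 °C | run made earlier |  |
| noon | 1.5 M | 0.70 equiv | 0.15 M | −10 °C | run made earlier |  |
| Saturday's | 1.5 M | 0.700 equiv | 0.300 M | 5 °C |  | 3.0 d |
| Tuesday's | 1.5 M | 0.700 equiv | 0.300 M | −15 °C |  | 3.0 d |
| Sunday's | 1.5 M | 0.700 equiv | 0.300 M |  | at −15 °C until 40 h, from then on at 5 °C | 3.0 d |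
midnight run (percent of the E charged)

| time / d | L / % | Z / % |
|---|---|---|
| 0.250 | 4.9 | 1.3 |
| 0.625 | 11.9 | 0.2 |
| 1.25 | 23.4 | 0 |
| 2.00 | 31.2 | 0 |
| 2.50 | 35.6 | 0 |
| 4.00 | 45.6 | 0 |

summer run (percent of the E charged)

| time / h | L / % | Z / % |
|---|---|---|
| 8.00 | 26.2 | 0 |
| 15.0 | 39.5 | 1.5 |
| 20.0 | 44.6 | 0.9 |
| 30.0 | 50.1 | 4.6 |
| 40.0 | 52.0 | 5.4 |

noon run (percent of the E charged)

| time / d | L / % | Z / % |
|---|---|---|
| 0.625 | 12.2 | 0 |
| 1.25 | 21.9 | 0 |
| 2.00 | 32.4 | 0 |
| 2.50 | 40.3 | 0 |
| 4.00 | 48.4 | 0.8 |

(readings scatter by 1 percentage point)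
- the flask that comes out highest in amount of L, in percent of the E charged, or "all alike" when all lie within 1.5 percentage points (Saturday's / Tuesday's / Sunday's / all alike)
- L at the end, in percent of the E charged, Saturday's
- L at the end, in percent of the E charged, Tuesday's
- L at the end, in percent of the E charged, Sunday's
- what was read earlier has a scatter of 1 percentage point, one standard deviation

The midnight and noon runs differ in both E and G, yet their percent curves lie close together, the gap in L being 4.7 percentage points at 2.50 d. We therefore read E as going to L by first-order loss, with concentration dropping out. The midnight reading at 1.25 d gives a constant of 0.213 d⁻¹ at −10 °C. The summer reading at 8.00 h gives 0.911 d⁻¹ at 1 °C. These two readings give an activation energy of 79.2 kJ mol⁻¹, and we extrapolate to 1.50 d⁻¹ at 5 °C and 0.106 d⁻¹ at −15 °C.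

Define the clock number, a Damköhler number: the constant times the time, summed over the temperatures a flask passes through, which counts lifetimes of E. Saturday's reaches 4.51, Tuesday's 0.317, Sunday's 2.18.

On this reading equal clock gives equal percent, so we set Tuesday's against the midnight run at 1.49 d, where interpolation gives 25.9 %. The summer run ended at clock 1.52, where first-order turnover allows 78.1 % but L and Z sum to 57.4 %. Replacing the summer L curve by the mean of its readings, 42.5 %, we count that gap as a loss of 0.321 per unit of clock. Decaying from the last summer reading, and adding no further L, we estimate 42.1 % for Sunday's and 19.9 % for Saturday's, so in our reckoning Sunday's stands higher than the others.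

Is one number enough? The same reckoning on the midnight run gives a loss of 0.543, more than the summer value. So the loss per unit of clock differs between these two runs, and our estimated heights carry that error.

The forecast calls the midnight–noon match “a compensation”, where we see first order. It names Sunday's, with 42 % for Saturday's, 40 % for Tuesday's and 45 % for Sunday's.

The simulation gives 18.3 % for Saturday's, 24.4 % for Tuesday's and 43.3 % for Sunday's, so Sunday's is highest.

    L + X ⇌ Z (K = 7.50 M⁻¹, k = 7.60 × 10⁻⁴ M⁻¹ min⁻¹, Ea = 80.0 kJ mol⁻¹, ΔH = −11.0 kJ mol⁻¹)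
    E + G → Q (k = 0.00150 M⁻¹ min⁻¹, Ea = 64.0 kJ mol⁻¹)
    E → L (k = 0.00120 min⁻¹, Ea = 83.0 kJ mol⁻¹)
    L → D (k = 3.00 × 10⁻⁴ min⁻¹, Ea = 86.0 kJ mol⁻¹)
    J → X (k = 2.10 × 10⁻⁴ min⁻¹, Ea = 101 kJ mol⁻¹)
    (constants at 5 °C)

At the end of Saturday's, L was being made more slowly than it was used up, at 0.0472 of that rate, each step taken net. The neighbour of Saturday's with 0.90 M of E has the same clock number, 4.51, and its L ends at 19.3 %.

(The numbers in the tables are calculated for an exercise, and the scatter is random.)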